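**Retrosynthetic overview**

- The target comes from its bis-TIPS ether by fluoride desilylation, and that ether from an open-chain (R)-2-aryl-3-(2-hydroxyaryl)propan-1-ol by Mitsunobu closure of the O1–C2 bond.
- Key disconnection C4–C4a: a catalytic enantioselective Friedel–Crafts ring opening of a prochiral 3-aryloxetane (B ring plus C2/C3/C4) by the C2v-symmetric A-ring resorcinol. This single step joins the two halves and sets C3.
- A-ring nucleophile: resorcinol → 2-iodoresorcinol → B-alkyl Suzuki coupling with hydroborated 2-methylbut-3-en-2-ol.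
- B-ring oxetane: 4,6-dibromoresorcinol → bis-TIPS ether → branched-selective prenyl Suzuki coupling (reverse prenyl) → Negishi coupling with oxetan-3-ylzinc iodide.
- Ring order: both benzene rings are bought, the oxetane is carried in as a masked C3 unit, and the dihydropyran ring is formed last.

Assumption: 4,6-dibromoresorcinol, prenyl-Bpin and 3-iodooxetane are bought; the sense of induction of the chiral acid in the key step cannot be predicted with certainty, so the catalyst enantiomer is chosen by a test run to deliver the (R)-alcohol.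

**Route**

Step 1
Reactants: 1 resorcinol (benzene-1,3-diol)
Product: 2 2-iodobenzene-1,3-diol
Conditions: I2 (1.05 equiv), NaHCO3 (1.1 equiv), H2O, 0 °C → rt
Reagents that add atoms: iodine, II
Why: Electrophilic aromatic iodination under mild bicarbonate conditions goes kinetically to C2 between the two hydroxyls (a standard preparative iodination of resorcinol); no stereocentre is formed.

Step 2
Reactants: 2 2-iodobenzene-1,3-diol; 3 2-methylbut-3-en-2-ol
Product: 5 2-(3-hydroxy-3-methylbutyl)benzene-1,3-diol, via B-alkyl-9-BBN adduct 4 (not isolated)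
Conditions: 3 (1.5 equiv), 9-BBN-H (1.6 equiv), THF, 0 °C → rt; then 2, Pd(dppf)Cl2 (5 mol %), K3PO4 (4 equiv), H2O, DMF, 60 °C
Reagents that add atoms: none
Why: Anti-Markovnikov hydroboration of the terminal alkene followed by B-alkyl Suzuki–Miyaura coupling joins the primary carbon to the aryl iodide; the tertiary OH reacts only slowly with 9-BBN and the phenols are carried as phenoxides.

Step 3
Reactants: 6 4,6-dibromobenzene-1,3-diol
Product: 7 1,5-dibromo-2,4-bis(triisopropylsilyloxy)benzene
Conditions: NaH (2.2 equiv), TIPSCl (2.2 equiv), THF, 0 °C → rt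
Reagents that add atoms: triisopropylsilyl chloride (TIPSCl), CC(C)[Si](Cl)(C(C)C)C(C)C
Why: O-silylation of the bis-phenoxide; TIPS is stable to aqueous base, organozinc, the acid catalyst and Mitsunobu conditions, and leaves with fluoride at the end without acid.

Step 4
Reactants: 7 1,5-dibromo-2,4-bis(triisopropylsilyloxy)benzene; 8 prenyl-Bpin (4,4,5,5-tetramethyl-2-(3-methylbut-2-en-1-yl)-1,3,2-dioxaborolane)
Product: 9 1-bromo-5-(2-methylbut-3-en-2-yl)-2,4-bis(triisopropylsilyloxy)benzene
Conditions: 7 (1.5 equiv), 8 (1.0 equiv), Pd precatalyst with a dialkylbiarylphosphine ligand screened for branched (γ) selectivity (3 mol %), aq K3PO4, THF, 40 °C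
Reagents that add atoms: none
Why: Ligand-controlled regiodivergent allyl–aryl Suzuki–Miyaura coupling, in which SE2' transmetalation puts Pd on the tertiary carbon and fast reductive elimination gives the 1,1-dimethylallyl arene; excess of the symmetric dibromide holds the reaction at mono-coupling and unreacted 7 is recycled.

Step 5
Reactants: 9 1-bromo-5-(2-methylbut-3-en-2-yl)-2,4-bis(triisopropylsilyloxy)benzene; 10 3-iodooxetane
Product: 12 3-[5-(2-methylbut-3-en-2-yl)-2,4-bis(triisopropylsilyloxy)phenyl]oxetane, via oxetan-3-ylzinc iodide 11 (not isolated)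
Conditions: 10 (1.5 equiv), Zn dust, LiCl, THF, 40 °C; then 9, Pd2(dba)3 (2.5 mol %), CPhos (10 mol %), THF/toluene, 60 °C
Reagents that add atoms: none
Why: Zinc insertion followed by Negishi sp3–sp2 cross-coupling with a ligand built for secondary alkylzincs and ortho-substituted aryl bromides; β-hydride elimination is disfavoured because it would give a strained oxete.

Step 6
Reactants: 12 3-[5-(2-methylbut-3-en-2-yl)-2,4-bis(triisopropylsilyloxy)phenyl]oxetane; 5 2-(3-hydroxy-3-methylbutyl)benzene-1,3-diol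
Product: 13 (2R)-3-[2,4-dihydroxy-3-(3-hydroxy-3-methylbutyl)phenyl]-2-[5-(2-methylbut-3-en-2-yl)-2,4-bis(triisopropylsilyloxy)phenyl]propan-1-ol
Conditions: STRIP (SPINOL-derived chiral phosphoric acid, 10 mol %) as the enantiomer that gives the (R)-alcohol, 5 (3 equiv), DCE, 50 °C
Reagents that add atoms: none
Why: Proposed new method: a chiral-phosphoric-acid-catalysed desymmetrising Friedel–Crafts ring opening, in which the acid proton activates the oxetane oxygen while the phosphoryl oxygen hydrogen-bonds a phenolic OH of 5, so that the ortho carbon (C4 of 5, the only reactive ring position because of its C2v symmetry) attacks one of the two enantiotopic oxetane CH2 groups in an SN2 sense with about 25 kcal/mol of strain release; the stereocentre (future C3) is set by the choice between the two CH2–O bonds and is not itself a reacting centre, so it cannot be scrambled; the closest known reaction types are chiral-phosphoric-acid-catalysed enantioselective openings of 3-substituted oxetanes by S, N, O and halide nucleophiles and phosphoric-acid-directed ortho-C-alkylation of phenols and naphthols; the TIPS groups stop the 2'-oxygen from opening the oxetane and shield C3' of the B ring.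

Step 7
Reactants: 13 (2R)-3-[2,4-dihydroxy-3-(3-hydroxy-3-methylbutyl)phenyl]-2-[5-(2-methylbut-3-en-2-yl)-2,4-bis(triisopropylsilyloxy)phenyl]propan-1-ol
Product: 14 (3R)-8-(3-hydroxy-3-methylbutyl)-3-[5-(2-methylbut-3-en-2-yl)-2,4-bis(triisopropylsilyloxy)phenyl]-3,4-dihydro-2H-chromen-7-ol
Conditions: PPh3 (1.3 equiv), DIAD (1.3 equiv), THF (0.02 M), 0 °C → rt
Reagents that add atoms: none
Why: Intramolecular Mitsunobu etherification (6-exo-tet) of the ortho phenol onto the primary alcohol, the standard isoflavan ring closure; the stereocentre is not a reacting centre, the tertiary alcohol is inert and the B-ring oxygens are blocked.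

Step 8
Reactants: 14 (3R)-8-(3-hydroxy-3-methylbutyl)-3-[5-(2-methylbut-3-en-2-yl)-2,4-bis(triisopropylsilyloxy)phenyl]-3,4-dihydro-2H-chromen-7-ol
Product: 15 4-[(3R)-7-hydroxy-8-(3-hydroxy-3-methylbutyl)-3,4-dihydro-2H-chromen-3-yl]-6-(2-methylbut-3-en-2-yl)benzene-1,3-diol (CNP0420388.1)
Conditions: TBAF (2.5 equiv), AcOH (2.5 equiv), THF, 0 °C → rt
Reagents that add atoms: none
Why: Buffered fluoride desilylation of the two aryl silyl ethers; no strong acid is used, so neither the tertiary alcohol nor the 1,1-dimethylallyl group cyclises onto a neighbouring phenol.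

**Compound list**

1 | resorcinol (benzene-1,3-diol) | Oc1cccc(O)c1 | starting material
2 | 2-iodobenzene-1,3-diol | Oc1cccc(O)c1I | intermediate
3 | 2-methylbut-3-en-2-ol | C=CC(C)(C)O | starting material
4 | 9-(3-hydroxy-3-methylbutyl)-9-borabicyclo[3.3.1]nonane | CC(C)(O)CCB1C2CCCC1CCC2 | intermediate
5 | 2-(3-hydroxy-3-methylbutyl)benzene-1,3-diol | CC(C)(O)CCc1c(O)cccc1O | intermediate
6 | 4,6-dibromobenzene-1,3-diol | Oc1cc(O)c(Br)cc1Br | starting material
7 | 1,5-dibromo-2,4-bis(triisopropylsilyloxy)benzene | CC(C)[Si](Oc1cc(O[Si](C(C)C)(C(C)C)C(C)C)c(Br)cc1Br)(C(C)C)C(C)C | intermediate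
8 | prenyl-Bpin, 4,4,5,5-tetramethyl-2-(3-methylbut-2-en-1-yl)-1,3,2-dioxaborolane | CC(C)=CCB1OC(C)(C)C(C)(C)O1 | starting material
9 | 1-bromo-5-(2-methylbut-3-en-2-yl)-2,4-bis(triisopropylsilyloxy)benzene | C=CC(C)(C)c1cc(Br)c(O[Si](C(C)C)(C(C)C)C(C)C)cc1O[Si](C(C)C)(C(C)C)C(C)C | intermediate
10 | 3-iodooxetane | IC1COC1 | starting material
11 | oxetan-3-ylzinc iodide | I[Zn]C1COC1 | intermediate
12 | 3-[5-(2-methylbut-3-en-2-yl)-2,4-bis(triisopropylsilyloxy)phenyl]oxetane | C=CC(C)(C)c1cc(C2COC2)c(O[Si](C(C)C)(C(C)C)C(C)C)cc1O[Si](C(C)C)(C(C)C)C(C)C | intermediate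
13 | (2R)-3-[2,4-dihydroxy-3-(3-hydroxy-3-methylbutyl)phenyl]-2-[5-(2-methylbut-3-en-2-yl)-2,4-bis(triisopropylsilyloxy)phenyl]propan-1-ol | C=CC(C)(C)c1cc([C@@H](Cc2ccc(O)c(CCC(C)(C)O)c2O)CO)c(O[Si](C(C)C)(C(C)C)C(C)C)cc1O[Si](C(C)C)(C(C)C)C(C)C | intermediate
14 | (3R)-8-(3-hydroxy-3-methylbutyl)-3-[5-(2-methylbut-3-en-2-yl)-2,4-bis(triisopropylsilyloxy)phenyl]-3,4-dihydro-2H-chromen-7-ol | C=CC(C)(C)c1cc([C@@H]2COc3c(ccc(O)c3CCC(C)(C)O)C2)c(O[Si](C(C)C)(C(C)C)C(C)C)cc1O[Si](C(C)C)(C(C)C)C(C)C | intermediate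
15 | 4-[(3R)-7-hydroxy-8-(3-hydroxy-3-methylbutyl)-3,4-dihydro-2H-chromen-3-yl]-6-(2-methylbut-3-en-2-yl)benzene-1,3-diol | C=CC(C)(C)c1cc([C@@H]2COc3c(ccc(O)c3CCC(C)(C)O)C2)c(O)cc1O | target

**Step count and risks**

Total step count: 8. Longest linear sequence: 6 steps (6 → 7 → 9 → 12 → 13 → 14 → 15); the A-ring branch (1 → 2 → 5) joins at step 6.

The three steps most likely to fail:

Step 6. The resorcinol may be too weak a nucleophile for the acid-activated oxetane. O-alkylation, double alkylation and participation by the electron-rich aryl group can compete, and the enantioselectivity is untested. The fallback sets out from 12 and 5 and comes back at 13; it keeps the oxetane desymmetrisation but makes the C–C bond in a separate cross-coupling. Oxetane 12 is opened with TMSBr under a chiral squaramide hydrogen-bond-donor catalyst (a known enantioselective bromide opening of 3-substituted oxetanes) to give [(2R)-3-bromo-2-[5-(2-methylbut-3-en-2-yl)-2,4-bis(triisopropylsilyloxy)phenyl]propoxy]trimethylsilane F1. In parallel 5 is monobrominated with NBS (MeCN, 0 °C; the symmetry allows only one regioisomer) to 4-bromo-2-(3-hydroxy-3-methylbutyl)benzene-1,3-diol F2, which is persilylated (TMSCl, Et3N, CH2Cl2) to its tris(trimethylsilyl) ether F3. F1 and F3 are joined by nickel-catalysed reductive cross-electrophile coupling (NiBr2·glyme, dtbbpy, Zn, NaI, DMA) to the tetra-O-trimethylsilyl ether of 13 F4. Methanolysis of the four TMS groups (citric acid, MeOH, rt), which leaves the TIPS ethers in place, gives 13.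

Step 4. The linear prenyl isomer, double coupling, or a sluggish reaction next to the OTIPS group may dominate. The fallback sets out from 7 and comes back at 9, building the 1,1-dimethylallyl group from a quaternary ester. Mono α-arylation of the lithium enolate of methyl isobutyrate with 7 (LiNCy2, Pd(dba)2/P(t-Bu)3, toluene, rt) gives methyl 2-[5-bromo-2,4-bis(triisopropylsilyloxy)phenyl]-2-methylpropanoate F5. DIBAL-H (CH2Cl2, −78 °C) reduces it to 2-[5-bromo-2,4-bis(triisopropylsilyloxy)phenyl]-2-methylpropanal F6, and Wittig methylenation (Ph3PCH3Br, KOt-Bu, THF) gives 9.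

Step 5. The hindered, electron-rich aryl bromide may couple poorly with the secondary zinc reagent, and zinc halide may open the oxetane. The fallback sets out from 9 and comes back at 12, building the oxetane ring instead of coupling it. Pd-catalysed α-arylation of diethyl malonate with 9 (Pd(dba)2/P(t-Bu)3, K3PO4, toluene, 70 °C) gives diethyl 2-[5-(2-methylbut-3-en-2-yl)-2,4-bis(triisopropylsilyloxy)phenyl]propanedioate F7. LiAlH4 (THF, 0 °C) gives 2-[5-(2-methylbut-3-en-2-yl)-2,4-bis(triisopropylsilyloxy)phenyl]propane-1,3-diol F8. One-pot treatment with n-BuLi (1 equiv) and TsCl (1 equiv), then a second equivalent of n-BuLi (THF, 0 → 60 °C), closes the ring through the racemic monotosylate 3-hydroxy-2-[5-(2-methylbut-3-en-2-yl)-2,4-bis(triisopropylsilyloxy)phenyl]propyl 4-methylbenzenesulfonate F9 (not isolated) to give 12.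

**Further compounds**

F1 | step 6 | [(2R)-3-bromo-2-[5-(2-methylbut-3-en-2-yl)-2,4-bis(triisopropylsilyloxy)phenyl]propoxy]trimethylsilane | C=CC(C)(C)c1cc([C@@H](CBr)CO[Si](C)(C)C)c(O[Si](C(C)C)(C(C)C)C(C)C)cc1O[Si](C(C)C)(C(C)C)C(C)C
F2 | step 6 | 4-bromo-2-(3-hydroxy-3-methylbutyl)benzene-1,3-diol | CC(C)(O)CCc1c(O)ccc(Br)c1O
F3 | step 6 | 1-bromo-2,4-bis(trimethylsilyloxy)-3-(3-methyl-3-trimethylsilyloxybutyl)benzene | C[Si](C)(C)Oc1ccc(Br)c(O[Si](C)(C)C)c1CCC(C)(C)O[Si](C)(C)C
F4 | step 6 | tetra-O-trimethylsilyl ether of 13, trimethyl[(2R)-3-[2,4-bis(trimethylsilyloxy)-3-(3-methyl-3-trimethylsilyloxybutyl)phenyl]-2-[5-(2-methylbut-3-en-2-yl)-2,4-bis(triisopropylsilyloxy)phenyl]propoxy]silane | C=CC(C)(C)c1cc([C@@H](Cc2ccc(O[Si](C)(C)C)c(CCC(C)(C)O[Si](C)(C)C)c2O[Si](C)(C)C)CO[Si](C)(C)C)c(O[Si](C(C)C)(C(C)C)C(C)C)cc1O[Si](C(C)C)(C(C)C)C(C)C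
F5 | step 4 | methyl 2-[5-bromo-2,4-bis(triisopropylsilyloxy)phenyl]-2-methylpropanoate | COC(=O)C(C)(C)c1cc(Br)c(O[Si](C(C)C)(C(C)C)C(C)C)cc1O[Si](C(C)C)(C(C)C)C(C)C
F6 | step 4 | 2-[5-bromo-2,4-bis(triisopropylsilyloxy)phenyl]-2-methylpropanal | O=CC(C)(C)c1cc(Br)c(O[Si](C(C)C)(C(C)C)C(C)C)cc1O[Si](C(C)C)(C(C)C)C(C)C
F7 | step 5 | diethyl 2-[5-(2-methylbut-3-en-2-yl)-2,4-bis(triisopropylsilyloxy)phenyl]propanedioate | CCOC(=O)C(C(=O)OCC)c1cc(C(C)(C)C=C)c(O[Si](C(C)C)(C(C)C)C(C)C)cc1O[Si](C(C)C)(C(C)C)C(C)C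
F8 | step 5 | 2-[5-(2-methylbut-3-en-2-yl)-2,4-bis(triisopropylsilyloxy)phenyl]propane-1,3-diol | OCC(CO)c1cc(C(C)(C)C=C)c(O[Si](C(C)C)(C(C)C)C(C)C)cc1O[Si](C(C)C)(C(C)C)C(C)C
F9 | step 5 | racemic 3-hydroxy-2-[5-(2-methylbut-3-en-2-yl)-2,4-bis(triisopropylsilyloxy)phenyl]propyl 4-methylbenzenesulfonate | Cc1ccc(cc1)S(=O)(=O)OCC(CO)c1cc(C(C)(C)C=C)c(O[Si](C(C)C)(C(C)C)C(C)C)cc1O[Si](C(C)C)(C(C)C)C(C)C
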